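## The problem

Compound 42 is built from two trans-fused oxepane–cyclohexane bicycles, rings A and B (C1–C11 with O5) and rings C and D (C14–C24 with O20), tied tail to tail by the C12–C13 ethylene bridge. The only bond between the halves therefore joins two methylenes, and a convergent synthesis from two bicycles of equal size is natural. There are nine stereocentres: C1, C4, C7, C10 and C11 in the hydroxy half and C14, C15, C21 and C24 in the keto half. The halves have the same absolute arrangement at the ring fusion and at the bridge-bearing carbon but are epimeric at the tertiary acetate carbon (C1 acetate axial, C24 acetate equatorial), and they are too far apart to control one another, so both must come from one enantiomeric series. Within each half the angular methyl (on C10 or C15), held axial by the trans fusion, shields one face of the cyclohexane and can control C11 and C1 or C14 and C24; the fusion oxygen (on C4 or C21) must stand cis to that methyl, the opposite of what reduction of a 2,2-disubstituted cyclohexane-1,3-dione gives directly. The seven-membered ethers resist direct closure because 7-endo etherification has to compete with 6-exo closure, and the fragile groups are the two tertiary acetates (elimination, acyl shift to a neighbouring alkoxide) and the C18 ketone, which must end beside a free C7 carbinol. The enabling feature is in ring D (C15, C16, C17, C18, C19, O20, C21): the carbonyl C18 sits between the fully substituted, oxygen-bearing C19 and the methylenes C17 and C16. Removing C17 leaves a 2,2-dimethyltetrahydropyran-3-one that closes by 6-endo opening of a prenyl epoxide on C15, and putting C17 back is a one-carbon ring expansion whose migrating carbon is fixed by the substitution pattern.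

## Retrosynthesis

Locants C1–C24 are those of 42 and are used for every intermediate.

**The C12=C13 bond.** 42 is traced to alkene 41 (hydrogenation, which also frees the C7 hydroxyl from its benzyl ether), 41 to tertiary alcohol 40 (C1 acetylation), and 40 to sulfone 38 and aldehyde 25 by a Julia–Kocienski olefination. Cuts at C11–C12 or C13–C14 would end on ring stereocentres flanked by fully substituted carbons, whereas C12=C13 joins two primary positions and the alkene geometry is erased. The cut gives two bicycles with the same absolute configuration at C4/C10/C11 and C21/C15/C14. The carbanion is placed on the hydroxy half, which then has no carbonyl group. The forward step must add to the C13 aldehyde faster than it enolises it or the C18 ketone, and the C1 oxygen is kept as a silyl ether because an acetate beside the C12 carbanion would be attacked.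

**Ring D.** Aldehyde 25 comes from alcohol 24 and benzyl ether 23. In 23 the C16–C17 and C17–C18 bonds are cut, C17 leaving as trimethylsilyldiazomethane 21, which gives pyranone 20 (forward via α-silyl ketone 22). The neighbouring cut O20–C19 would need a 7-endo epoxide opening that must beat 6-exo closure; this cut keeps both ether bonds and asks only for a one-carbon insertion. 20 is a six-membered ether whose carbonyl carbon is the one that ends as C18. The forward reaction must move C16, not C19, and it is placed after all hydride and organometallic steps of the keto half so that the C18 carbonyl is never masked or re-made.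

**C24 and C14 of the keto half.** 20 is led back through 19, 18, 17 and diol 16 to hydroxy ester 15, epoxy ester 14, enoate 13, enol triflate 12, methyl ketone 11 and ketone 10; the bonds cut are C24–O, C13–C14 and C24–CH3. Methyl addition to a C24 ketone would place the hydroxyl axial, which is the C1 arrangement of the other half. An equatorial C24 oxygen needs oxygen delivery to an alkene face, here the face of the tetrasubstituted C14=C24 bond opposite the axial C15 methyl. 10 has no stereocentre in the carbocycle beyond the ring fusion. The forward steps need face-selective epoxidation, cleavage of the C14–O bond only, and protonation of C14 from the same open face.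

**Rings A and B.** Sulfone 38 is taken back to 37, sulfide 36, ketone 35 and enone 34 (cuts C1–CH3 and C12–S). 34 comes from 33 and 32, and these from oxepanol 31, oxepanone 30 (forward via 29), pyranone 28, 27, 26 and again ketone 10 (cuts: C8 out of ring A, C11=C12). Here methyl addition to the C1 ketone is wanted, because it gives the axial hydroxyl of this half, and the exocyclic enone lets sulfur enter by conjugate addition with C11 settling equatorial. Ring A uses the same one-carbon expansion, done early on 28 because the C7 carbonyl is reduced anyway and the carbinol must be set under reagent control and protected before ring B is built. The branch shares steps 1–7 with the keto half.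

**The pyran ring.** 10 is derived from 9, 8 and pyranol 7, and 7 from epoxy alcohol 6 and alkene 5 by cutting O20–C19. Closure at the tertiary epoxide carbon by the equatorial C21 hydroxyl is a 6-endo process favoured by the substitution of C19 and by the strain of the alternative trans-fused five-membered ether. A halo- or selenoetherification would leave a C18 substituent that is harder to turn into the ketone. The forward step needs the C21 hydroxyl trans to the side chain and the C14 oxygen blocked, since a free C14 hydroxyl (cis to the chain) would close a cis-fused ether.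

**C15 and C21.** 5 is the anti-1,3-diol monoacetate of ketol 4, which comes from dione 3 and thus from 1 and 2 (cuts C21–H and C15–C16). Reduction of 3 by yeast or hydride puts the new hydroxyl cis to the prenyl group, the wrong relationship for C21. That carbinol is therefore assigned to C14, where it is later oxidised after fixing C15. The C21 hydroxyl is made from the remaining ketone by hydride delivery from the C14 oxygen, which places it trans to the prenyl group and leaves the C14 oxygen acetylated in the same operation. The forward steps ask for enantiotopic-group selection in the reduction of 3 and a 1,3-anti reduction across a quaternary carbon.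

## Roads not taken

Alternative 1: Ring B would be assembled by cutting C9–C10 and C11–C12 together. A homoprenyl organomagnesium reagent, under copper catalysis, adds to C10 of silyloxy enone A1 anti to the silyloxy group, and the magnesium enolate is trapped at C11 by a one-carbon aldehyde electrophile to give ketone A2. One step sets the C4/C10 relationship that costs steps 2 and 3 here, and delivers the C1 ketone with the C12 arm in place, a pattern that takes steps 21 and 27–29 here. The weak points are the multistep asymmetric supply of A1, the slow formation of a quaternary centre beside a silyloxy-bearing carbon, and an unreliable enolate hydroxymethylation. The main weakness is what follows: A2 already carries C6–C9, so ring A must be closed as an oxepane, with the C4 hydroxyl opening a C6–C7 epoxide 7-endo against 6-exo closure. The keto half would also need a separate solution for its equatorial C24 oxygen. For the carbocycle this road is shorter. The chosen plan sets against it a six-membered ether closure without a comparably easy competing mode, a regiochemically predetermined insertion, and one intermediate (10) that feeds both halves.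

Alternative 2: The cut runs through C4–C10 and C8–C9 in one photochemical step, with later cleavage of C4–C8. Irradiation near 350 nm of a furanone carrying the alkene on a tether would give the straight (2+2) adduct A3, which holds ring B and, inside a cyclobutane, all atoms of ring A; fragmentation of C4–C8 then releases the oxepanone. It forms two carbon–carbon bonds and the quaternary C10 in one operation and gives the seven-membered ketone directly. Against it stand the straight-versus-crossed regiochemistry, the lack of any handle for absolute configuration, and the fact that C4 becomes a stereocentre only when the cyclobutane is cleaved, so the trans fusion is not secured. The C1 ketal and C11 arm would still need elaboration. In bond economy this road is better. The chosen plan offers ground-state control of every centre (C15 by enzyme, C21 by intramolecular hydride delivery, the rest by the axial methyl).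

Alternative 3: Rings A and B would be cut at O5–C6 and C10–C11 and formed in one cascade. A silyl triflate with a hindered pyridine base opens the terminal epoxide of an acyclic precursor at C6 toward the oxygen of the internal epoxide, and the allylsilane carbon C11 opens the resulting epoxonium ion at C10 with inversion, giving A4 with an exocyclic C1 methylene and a free C7 carbinol. This is the shortest road: two rings and the C4, C7, C10 and C11 centres in one step from epoxides set by reagent control. A4 also suits the keto half, since oxidation at C7 gives the ketone and epoxidation–reduction of the methylene gives an equatorial tertiary alcohol. Its weak points are the modest efficiency typical of such cascades (competing opening modes, early termination), the need for a diastereomerically pure bis-epoxide allylsilane, and the axial C1 hydroxyl of the hydroxy half, which is the less accessible epimer from an exocyclic methylene. In step count it is clearly superior. The chosen plan sets against it that each ring and stereocentre is made in a separately controllable, precedented step and that one intermediate serves both halves.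

Key step: step 18

Assumption: the baker's yeast reduction of 3 is taken to follow the (2S,3S) course established for the 2-allyl and 2-propargyl analogues.

## Steps

Step 1
Reactants: 1 2-methylcyclohexane-1,3-dione; 2 1-bromo-3-methylbut-2-ene
Product: 3 prenyl dione (2-methyl-2-(3-methylbut-2-en-1-yl)cyclohexane-1,3-dione)
Conditions: NaOH (1 M aq.), rt
Reagents that add atoms: none
Why: C-Alkylation of the cyclic 1,3-dione enolate by the allylic bromide; in water the enolate oxygen is hydrogen-bonded and attack through C2 dominates, and the product cannot be alkylated again. No stereocentre is formed.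

Step 2
Reactants: 3 prenyl dione
Product: 4 ketol ((2S,3S)-3-hydroxy-2-methyl-2-(3-methylbut-2-en-1-yl)cyclohexan-1-one)
Conditions: baker's yeast (Saccharomyces cerevisiae), sucrose, H2O, 30 °C
Reagents that add atoms: none
Why: Enantiotopic-group-selective microbial ketone reduction; hydride goes to the re face of one carbonyl, anti to the larger 2-substituent, so the hydroxyl (future C14) is cis to prenyl and C15 is fixed. The minor (2R,3S) isomer, which would lead to a diastereomeric series, is removed by chromatography.

Step 3
Reactants: 4 ketol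
Product: 5 hydroxy acetate ((1S,2R,3S)-3-hydroxy-2-methyl-2-(3-methylbut-2-en-1-yl)cyclohexyl acetate)
Conditions: CH3CHO (6 equiv), SmI2 (0.25 equiv), THF, −10 °C
Reagents that add atoms: acetaldehyde, CC=O
Why: Evans–Tishchenko reduction; the samarium-bound hemiacetal formed on the axial C14 oxygen transfers its hydride to C21 through a six-membered chair, so the new C21–H is cis to the C14 oxygen and the C21 hydroxyl is trans to prenyl and cis to the C15 methyl. The directing oxygen emerges as its acetate, which differentiates the two oxygens.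

Step 4
Reactants: 5 hydroxy acetate
Product: 7 pyranol acetate (3S,4aR,5S,8aS)-3-hydroxy-2,2,4a-trimethyloctahydro-2H-chromen-5-yl acetate, via epoxy alcohol 6 (not isolated)
Conditions: 1,2:4,5-di-O-isopropylidene-β-L-erythro-2,3-hexodiulo-2,6-pyranose (L-fructose-derived Shi ketone, 0.3 equiv), Oxone (2KHSO5·KHSO4·K2SO4), K2CO3, n-Bu4NHSO4, MeCN/CH2(OMe)2/aq. Na2B4O7, 0 °C; extractive work-up, then camphorsulfonic acid (0.1 equiv), CH2Cl2, 0 °C to rt
Reagents that add atoms: potassium peroxymonosulfate, [K+].[O-]S(=O)(=O)OO
Why: Shi epoxidation gives the (S)-epoxide 6 under reagent control; acid then triggers 6-endo opening at the tertiary C19 by the equatorial C21 hydroxyl (Markovnikov, chair transition state), the 5-exo mode being disfavoured by the strained trans-fused five-membered ether. C18 is only a placeholder (the D-fructose-derived ketone would give its equally usable epimer); the trans fusion follows from C15 and C21.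

Step 5
Reactants: 7 pyranol acetate
Product: 8 silyl ether acetate (3-[(tert-butyldimethylsilyl)oxy]-2,2,4a-trimethyloctahydro-2H-chromen-5-yl acetate)
Conditions: TBSOTf, 2,6-lutidine, CH2Cl2, 0 °C
Reagents that add atoms: tert-butyldimethylsilyl triflate, CC(C)(C)[Si](C)(C)OS(=O)(=O)C(F)(F)F
Why: Silyl triflate silylation of the hindered secondary C18 hydroxyl; the ether must last through the enolate, palladium, peracid, SmI2 and hydride steps.

Step 6
Reactants: 8 silyl ether acetate
Product: 9 C14 alcohol (3-[(tert-butyldimethylsilyl)oxy]-2,2,4a-trimethyloctahydro-2H-chromen-5-ol)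
Conditions: K2CO3, MeOH, 40 °C
Reagents that add atoms: none
Why: Base-catalysed methanolysis (transesterification) of the C14 acetate; the silyl ether is inert.

Step 7
Reactants: 9 C14 alcohol
Product: 10 bicyclic ketone (3-[(tert-butyldimethylsilyl)oxy]-2,2,4a-trimethyloctahydro-5H-chromen-5-one)
Conditions: Dess–Martin periodinane, NaHCO3, CH2Cl2, rt
Reagents that add atoms: none
Why: Dess–Martin oxidation of the axial C14 carbinol; the stereocentre that fixed C15 and directed step 3 is deleted, and 10 is the branch point for both halves.

Step 8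
Reactants: 10 bicyclic ketone
Product: 11 methyl ketone (3-[(tert-butyldimethylsilyl)oxy]-2,2,4a,6-tetramethyloctahydro-5H-chromen-5-one, both C24 epimers)
Conditions: LiN(iPr)2, THF, −78 °C; MeI, −78 to −20 °C
Reagents that add atoms: iodomethane, CI
Why: Enolate alkylation; C24 is the only enolisable position because C15 is quaternary, and the epimer ratio at C24 is immaterial because step 9 makes this carbon trigonal.

Step 9
Reactants: 11 methyl ketone
Product: 12 enol triflate (3-[(tert-butyldimethylsilyl)oxy]-2,2,4a,6-tetramethyl-3,4,4a,7,8,8a-hexahydro-2H-chromen-5-yl trifluoromethanesulfonate)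
Conditions: KN(SiMe3)2, THF, −78 to 0 °C; PhNTf2, 0 °C
Reagents that add atoms: N-phenylbis(trifluoromethanesulfonimide), O=S(=O)(N(c1ccccc1)S(=O)(=O)C(F)(F)F)C(F)(F)F
Why: O-Sulfonylation of the only possible (tetrasubstituted) enolate gives the enol triflate, as with 2,2,6-trisubstituted cyclohexanones.

Step 10
Reactants: 12 enol triflate
Product: 13 enoate (methyl 3-[(tert-butyldimethylsilyl)oxy]-2,2,4a,6-tetramethyl-3,4,4a,7,8,8a-hexahydro-2H-chromene-5-carboxylate)
Conditions: Pd(OAc)2 (5 mol %), Ph2P(CH2)3PPh2, CO (1 atm), MeOH, Et3N, DMF, 70 °C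
Reagents that add atoms: carbon monoxide, [C-]#[O+]; methanol, CO
Why: Palladium-catalysed methoxycarbonylation of an enol triflate (oxidative addition to zerovalent palladium, CO insertion, methanolysis of the acyl complex); it brings in C13 at the ester level.

Step 11
Reactants: 13 enoate
Product: 14 epoxy ester (methyl 3-[(tert-butyldimethylsilyl)oxy]-5,6-epoxy-2,2,4a,6-tetramethyloctahydro-2H-chromene-5-carboxylate)
Conditions: mCPBA, NaHCO3, CH2Cl2, rt to 40 °C
Reagents that add atoms: 3-chloroperbenzoic acid, OOC(=O)c1cccc(Cl)c1
Why: Prilezhaev epoxidation; the peracid attacks the C14=C24 face anti to the axial C15 methyl, which places the C24 oxygen on that face.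

Step 12
Reactants: 14 epoxy ester
Product: 15 hydroxy ester (methyl 3-[(tert-butyldimethylsilyl)oxy]-6-hydroxy-2,2,4a,6-tetramethyloctahydro-2H-chromene-5-carboxylate)
Conditions: SmI2 (2.5 equiv), MeOH, THF, −78 °C
Reagents that add atoms: none
Why: SmI2 reduction of an α,β-epoxy ester cleaves only the Cα–O bond, so the oxygen stays on C24 with its configuration (equatorial OH, axial methyl). The samarium enolate is protonated at C14 from the face anti to the two axial methyl groups, giving the equatorial ester.

Step 13
Reactants: 15 hydroxy ester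
Product: 16 diol (3-[(tert-butyldimethylsilyl)oxy]-5-(hydroxymethyl)-2,2,4a,6-tetramethyloctahydro-2H-chromen-6-ol)
Conditions: LiAlH4, THF, 0 °C
Reagents that add atoms: none
Why: Hydride reduction of the ester to the primary C13 alcohol; silyl ether and tertiary alcohol are untouched.

Step 14
Reactants: 16 diol
Product: 17 benzyl ether alcohol (5-[(benzyloxy)methyl]-3-[(tert-butyldimethylsilyl)oxy]-2,2,4a,6-tetramethyloctahydro-2H-chromen-6-ol)
Conditions: NaH (1.1 equiv), BnBr, n-Bu4NI, THF, 0 °C to rt
Reagents that add atoms: benzyl bromide, BrCc1ccccc1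
Why: Williamson etherification; the primary alkoxide forms and reacts far faster than the hindered tertiary one, so only the C13 hydroxyl is benzylated.

Step 15
Reactants: 17 benzyl ether alcohol
Product: 18 C24 acetate (5-[(benzyloxy)methyl]-3-[(tert-butyldimethylsilyl)oxy]-2,2,4a,6-tetramethyloctahydro-2H-chromen-6-yl acetate)
Conditions: Ac2O, Et3N, 4-(dimethylamino)pyridine, CH2Cl2, 40 °C
Reagents that add atoms: acetic anhydride, CC(=O)OC(C)=O
Why: Nucleophile-catalysed acylation of the equatorial tertiary C24 hydroxyl through the N-acetylpyridinium ion.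

Step 16
Reactants: 18 C24 acetate
Product: 19 C18 alcohol (5-[(benzyloxy)methyl]-3-hydroxy-2,2,4a,6-tetramethyloctahydro-2H-chromen-6-yl acetate)
Conditions: HF·pyridine, pyridine, THF, 0 °C to rt
Reagents that add atoms: none
Why: Fluoride cleavage of the secondary silyl ether; acetate and benzyl ether are stable to buffered HF·pyridine.

Step 17
Reactants: 19 C18 alcohol
Product: 20 pyranone (5-[(benzyloxy)methyl]-2,2,4a,6-tetramethyl-3-oxooctahydro-2H-chromen-6-yl acetate)
Conditions: Dess–Martin periodinane, NaHCO3, CH2Cl2, rt
Reagents that add atoms: none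
Why: Dess–Martin oxidation; C18 becomes trigonal, so the placeholder centre from step 4 disappears.

Step 18
Reactants: 20 pyranone; 21 trimethylsilyldiazomethane
Product: 23 oxepanone 6-[(benzyloxy)methyl]-2,2,5a,7-tetramethyl-3-oxodecahydro-1-benzoxepin-7-yl acetate, via α-silyl oxepanone 22 (not isolated)
Conditions: 21 (1.5 equiv), BF3·OEt2 (1.2 equiv), CH2Cl2, −78 °C; then pyridinium p-toluenesulfonate, MeOH, rt
Reagents that add atoms: none
Why: BF3 activates the C18 carbonyl and the diazo carbon of 21 adds to it; loss of N2 is coupled with a 1,2-shift of the C16–C18 bond to that carbon, which becomes C17 (new C16–C17 and C17–C18 bonds) while the C18 carbonyl is regenerated. The closest known reaction type is the Lewis acid-promoted Tiffeneau–Demjanov-type homologation of cyclic ketones with trimethylsilyldiazomethane, which is documented for tetrahydropyran-3-ones. Ring D is therefore not closed by a cyclisation: the six-membered ether is enlarged to the seven-membered one by insertion of one carbon, with both O20 bonds untouched. The step needs migration of C16 rather than C19; C19 is quaternary and bears the electron-withdrawing ring oxygen, and the bulky silyl group favours the transition state in which the unhindered methylene migrates. The α-silyl ketone 22 is too hindered to be homologated again and is protodesilylated by the acidic methanol. No stereocentre is formed: C16 moves with its bond to C15 intact, so C15 and the trans fusion are unchanged. The tertiary acetate and the benzyl ether tolerate BF3·OEt2 at −78 °C.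

Step 19
Reactants: 23 oxepanone
Product: 24 C13 alcohol (6-(hydroxymethyl)-2,2,5a,7-tetramethyl-3-oxodecahydro-1-benzoxepin-7-yl acetate)
Conditions: H2 (1 atm), Pd/C (10 wt %), EtOAc, rt
Reagents that add atoms: none
Why: Hydrogenolysis of the benzyl ether under neutral conditions, which avoids base-promoted acetyl migration from O24 to the freed C13 hydroxyl; ketone and acetate are inert.

Step 20
Reactants: 24 C13 alcohol
Product: 25 aldehyde (6-formyl-2,2,5a,7-tetramethyl-3-oxodecahydro-1-benzoxepin-7-yl acetate)
Conditions: Dess–Martin periodinane, NaHCO3, CH2Cl2, 0 °C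
Reagents that add atoms: none
Why: Buffered Dess–Martin oxidation; neutral conditions avoid β-elimination of the acetate and epimerisation at C14 (the equatorial formyl group is also the thermodynamic one), and 25 is used without chromatography.

Step 21
Reactants: 10 bicyclic ketone
Product: 26 methylidene silyl ether (tert-butyldimethyl[(2,2,4a-trimethyl-5-methylideneoctahydro-2H-chromen-3-yl)oxy]silane)
Conditions: Ph3PCH3Br, KOtBu, toluene, 80 °C
Reagents that add atoms: methyltriphenylphosphonium bromide, C[P+](c1ccccc1)(c1ccccc1)c1ccccc1.[Br-]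
Why: Wittig methylenation of the hindered C11 ketone with excess ylide at elevated temperature; it introduces C12.

Step 22
Reactants: 26 methylidene silyl ether
Product: 27 methylidene pyranol (2,2,4a-trimethyl-5-methylideneoctahydro-2H-chromen-3-ol)
Conditions: HF·pyridine, pyridine, THF, 0 °C to rt
Reagents that add atoms: none
Why: Fluoride desilylation; the 1,1-disubstituted alkene survives the buffered reagent.

Step 23
Reactants: 27 methylidene pyranol
Product: 28 methylidene pyranone (2,2,4a-trimethyl-5-methylidenehexahydro-2H-chromen-3(4H)-one)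
Conditions: Dess–Martin periodinane, NaHCO3, CH2Cl2, rt
Reagents that add atoms: none
Why: Dess–Martin oxidation gives the pyranone of the hydroxy half.

Step 24
Reactants: 28 methylidene pyranone; 21 trimethylsilyldiazomethane
Product: 30 methylidene oxepanone 2,2,5a-trimethyl-6-methylideneoctahydro-1-benzoxepin-3(2H)-one, via α-silyl methylidene oxepanone 29 (not isolated)
Conditions: 21 (1.5 equiv), BF3·OEt2 (1.2 equiv), CH2Cl2, −78 °C; then pyridinium p-toluenesulfonate, MeOH, rt
Reagents that add atoms: none
Why: The same Lewis acid-promoted diazoalkane homologation as in step 18, here inserting C8 between C9 and C7; the methylene C9 migrates in preference to the quaternary, oxygen-bearing C6, and the unactivated alkene does not react at −78 °C.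

Step 25
Reactants: 30 methylidene oxepanone
Product: 31 oxepanol ((3S)-2,2,5a-trimethyl-6-methylidenedecahydro-1-benzoxepin-3-ol)
Conditions: (R)-1-methyl-3,3-diphenyltetrahydro-1H,3H-pyrrolo[1,2-c][1,3,2]oxazaborole (0.2 equiv), BH3·SMe2, THF, −20 °C
Reagents that add atoms: none
Why: Corey–Bakshi–Shibata reduction; the ketone binds the catalyst boron anti to its larger substituent (quaternary C6), and hydride delivery gives the (S)-carbinol at C7 (hydroxyl on the face opposite the C10 methyl). Catalysed carbonyl reduction at −20 °C outpaces hydroboration of the hindered alkene.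

Step 26
Reactants: 31 oxepanol
Product: 32 benzyl ether (3-(benzyloxy)-2,2,5a-trimethyl-6-methylidenedecahydro-1-benzoxepine)
Conditions: 2-benzyloxy-1-methylpyridinium triflate, MgO, PhCF3, 85 °C
Reagents that add atoms: 2-benzyloxy-1-methylpyridinium triflate, C[n+]1ccccc1OCc1ccccc1.[O-]S(=O)(=O)C(F)(F)F
Why: Dudley benzylation (benzyl transfer from the pyridinium salt) under neutral conditions suits the hindered carbinol beside C6 and spares the acid-sensitive exocyclic alkene.

Step 27
Reactants: 32 benzyl ether
Product: 33 allylic alcohol (3-(benzyloxy)-2,2,5a-trimethyl-6-methylidenedecahydro-1-benzoxepin-7-ol, both C1 epimers)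
Conditions: SeO2 (0.3 equiv), t-BuOOH, CH2Cl2, rt
Reagents that add atoms: tert-butyl hydroperoxide, CC(C)(C)OO
Why: SeO2 allylic oxidation (ene reaction, then [2,3]-sigmatropic shift); C1 is the only allylic carbon bearing hydrogen because C10 is quaternary, and the alkene returns to the exocyclic position. The C1 carbinol configuration is irrelevant.

Step 28
Reactants: 33 allylic alcohol
Product: 34 enone (3-(benzyloxy)-2,2,5a-trimethyl-6-methylideneoctahydro-1-benzoxepin-7(2H)-one)
Conditions: Dess–Martin periodinane, NaHCO3, CH2Cl2, 0 °C
Reagents that add atoms: none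
Why: Dess–Martin oxidation of the allylic alcohol to the α-methylidene ketone, which is used promptly.

Step 29
Reactants: 34 enone
Product: 35 sulfide ketone (3-(benzyloxy)-2,2,5a-trimethyl-6-{[(1-phenyl-1H-tetrazol-5-yl)sulfanyl]methyl}octahydro-1-benzoxepin-7(2H)-one)
Conditions: 1-phenyl-1H-tetrazole-5-thiol, Et3N (0.1 equiv), CH2Cl2, rt
Reagents that add atoms: 1-phenyl-1H-tetrazole-5-thiol, Sc1nnnn1-c1ccccc1
Why: Thia-Michael addition of the acidic thiol to the exocyclic enone; C11 is protonated from the face anti to the axial C10 methyl and is in any case equilibrated by the amine to the equatorial C12 arm (C11–H axial, cis to C4–H).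

Step 30
Reactants: 35 sulfide ketone
Product: 36 sulfide alcohol (3-(benzyloxy)-2,2,5a,7-tetramethyl-6-{[(1-phenyl-1H-tetrazol-5-yl)sulfanyl]methyl}decahydro-1-benzoxepin-7-ol)
Conditions: MeMgBr, CeCl3, THF, −78 °C
Reagents that add atoms: methylmagnesium bromide, C[Mg]Br
Why: Organocerium 1,2-addition (low basicity suppresses enolisation and loss of the thiolate); the axial C10 methyl blocks axial attack, so the methyl group enters equatorially and the C1 hydroxyl is axial, syn to the C10 methyl, as C1 requires.

Step 31
Reactants: 36 sulfide alcohol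
Product: 37 sulfone alcohol (3-(benzyloxy)-2,2,5a,7-tetramethyl-6-{[(1-phenyl-1H-tetrazol-5-yl)sulfonyl]methyl}decahydro-1-benzoxepin-7-ol)
Conditions: (NH4)6Mo7O24·4H2O (0.1 equiv), H2O2 (30 % aq.), EtOH, 0 °C to rt
Reagents that add atoms: hydrogen peroxide, OO
Why: Molybdate-catalysed peroxide oxidation of the sulfide to the sulfone; tertiary alcohol, benzyl ether and ring ether are inert.

Step 32
Reactants: 37 sulfone alcohol
Product: 38 sulfone silyl ether (C1 trimethylsilyl ether of 37)
Conditions: TMSOTf, 2,6-lutidine, CH2Cl2, −78 to 0 °C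
Reagents that add atoms: trimethylsilyl triflate, C[Si](C)(C)OS(=O)(=O)C(F)(F)F
Why: Silylation of the hindered tertiary alcohol; it masks the C1 oxygen so that its alkoxide cannot attack the tetrazole ring (Smiles-type transfer) in step 33.

Step 33
Reactants: 38 sulfone silyl ether; 25 aldehyde
Product: 40 coupled alcohol (C12=C13 alkene; C1 hydroxyl; C7 benzyl ether; C24 acetate; C18 ketone), via coupled silyl ether 39 (not isolated)
Conditions: KN(SiMe3)2, THF, −78 °C, 30 min; 25, −78 to −20 °C; then HCl (1 M aq.), THF, 0 °C
Reagents that add atoms: none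
Why: Julia–Kocienski olefination: the potassium sulfonyl carbanion adds to the aldehyde, and Smiles rearrangement with loss of SO2 and the tetrazolone gives the C12=C13 alkene. Addition at −78 °C should be faster than enolisation of or attack on the hindered C18 ketone, and the equatorial C24 acetate is poorly aligned for E1cB loss. Dilute acid removes the tertiary trimethylsilyl ether; alkene geometry is irrelevant and no stereocentre is formed.

Step 34
Reactants: 40 coupled alcohol
Product: 41 coupled diacetate (12,13-didehydro 7-O-benzyl derivative of 42)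
Conditions: Ac2O, Sc(OTf)3 (5 mol %), MeCN, −20 °C
Reagents that add atoms: acetic anhydride, CC(=O)OC(C)=O
Why: Sc(OTf)3-catalysed acetylation, a method suited to hindered tertiary alcohols; the C7 oxygen is still benzylated, so only the C1 hydroxyl reacts.

Step 35
Reactants: 41 coupled diacetate
Product: 42 target compound
Conditions: H2 (1 atm), Pd/C (10 wt %), EtOAc/EtOH, rt
Reagents that add atoms: none
Why: Heterogeneous hydrogenation saturates the disubstituted alkene and hydrogenolyses the C7 benzyl ether in one operation; ketone and acetates are stable and no stereocentre is formed.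

## Compound list

1 | 2-methylcyclohexane-1,3-dione | CC1C(=O)CCCC1=O | starting material
2 | 1-bromo-3-methylbut-2-ene | CC(C)=CCBr | starting material
3 | 2-methyl-2-(3-methylbut-2-en-1-yl)cyclohexane-1,3-dione | CC(C)=CCC1(C)C(=O)CCCC1=O | intermediate
4 | (2S,3S)-3-hydroxy-2-methyl-2-(3-methylbut-2-en-1-yl)cyclohexan-1-one (hydroxyl cis to prenyl; carbinol = C14, ketone = C21) | O=C1CCC[C@H](O)[C@]1(C)CC=C(C)C | intermediate
5 | (1S,2R,3S)-3-hydroxy-2-methyl-2-(3-methylbut-2-en-1-yl)cyclohexyl acetate (acetate cis, hydroxyl trans to prenyl) | O[C@H]1CCC[C@H](OC(C)=O)[C@]1(C)CC=C(C)C | intermediate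
6 | (1S,2R,3S)-2-{[(2S)-3,3-dimethyloxiran-2-yl]methyl}-3-hydroxy-2-methylcyclohexyl acetate | O[C@H]1CCC[C@H](OC(C)=O)[C@]1(C)C[C@@H]2OC2(C)C | intermediate
7 | (3S,4aR,5S,8aS)-3-hydroxy-2,2,4a-trimethyloctahydro-2H-chromen-5-yl acetate (trans-fused; 3-OH equatorial, 5-OAc axial) | C1CC[C@@H]2OC(C)(C)[C@@H](O)C[C@@]2(C)[C@H]1OC(C)=O | intermediate
8 | 3-[(tert-butyldimethylsilyl)oxy]-2,2,4a-trimethyloctahydro-2H-chromen-5-yl acetate, stereocentres as in 7 | C1CC[C@@H]2OC(C)(C)[C@@H](O[Si](C)(C)C(C)(C)C)C[C@@]2(C)[C@H]1OC(C)=O | intermediate
9 | 3-[(tert-butyldimethylsilyl)oxy]-2,2,4a-trimethyloctahydro-2H-chromen-5-ol, stereocentres as in 7 | C1CC[C@@H]2OC(C)(C)[C@@H](O[Si](C)(C)C(C)(C)C)C[C@@]2(C)[C@H]1O | intermediate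
10 | 3-[(tert-butyldimethylsilyl)oxy]-2,2,4a-trimethyloctahydro-5H-chromen-5-one (trans-fused; C15, C18, C21 as in 7) | C1CC[C@@H]2OC(C)(C)[C@@H](O[Si](C)(C)C(C)(C)C)C[C@@]2(C)C1=O | intermediate
11 | 3-[(tert-butyldimethylsilyl)oxy]-2,2,4a,6-tetramethyloctahydro-5H-chromen-5-one (both C24 epimers; other centres as in 10) | CC1CC[C@@H]2OC(C)(C)[C@@H](O[Si](C)(C)C(C)(C)C)C[C@@]2(C)C1=O | intermediate
12 | 3-[(tert-butyldimethylsilyl)oxy]-2,2,4a,6-tetramethyl-3,4,4a,7,8,8a-hexahydro-2H-chromen-5-yl trifluoromethanesulfonate | CC=1CC[C@@H]2OC(C)(C)[C@@H](O[Si](C)(C)C(C)(C)C)C[C@@]2(C)C=1OS(=O)(=O)C(F)(F)F | intermediate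
13 | methyl 3-[(tert-butyldimethylsilyl)oxy]-2,2,4a,6-tetramethyl-3,4,4a,7,8,8a-hexahydro-2H-chromene-5-carboxylate | CC=1CC[C@@H]2OC(C)(C)[C@@H](O[Si](C)(C)C(C)(C)C)C[C@@]2(C)C=1C(=O)OC | intermediate
14 | methyl 3-[(tert-butyldimethylsilyl)oxy]-5,6-epoxy-2,2,4a,6-tetramethyloctahydro-2H-chromene-5-carboxylate (epoxide oxygen anti to the C15 methyl) | C[C@]13CC[C@@H]2OC(C)(C)[C@@H](O[Si](C)(C)C(C)(C)C)C[C@@]2(C)[C@@]1(C(=O)OC)O3 | intermediate
15 | methyl 3-[(tert-butyldimethylsilyl)oxy]-6-hydroxy-2,2,4a,6-tetramethyloctahydro-2H-chromene-5-carboxylate (C24 hydroxyl equatorial and anti to the C15 methyl, C24 methyl axial, C14 ester equatorial) | O[C@@]1(C)CC[C@@H]2OC(C)(C)[C@@H](O[Si](C)(C)C(C)(C)C)C[C@@]2(C)[C@@H]1C(=O)OC | intermediate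
16 | 3-[(tert-butyldimethylsilyl)oxy]-5-(hydroxymethyl)-2,2,4a,6-tetramethyloctahydro-2H-chromen-6-ol, centres as in 15 | O[C@@]1(C)CC[C@@H]2OC(C)(C)[C@@H](O[Si](C)(C)C(C)(C)C)C[C@@]2(C)[C@@H]1CO | intermediate
17 | 5-[(benzyloxy)methyl]-3-[(tert-butyldimethylsilyl)oxy]-2,2,4a,6-tetramethyloctahydro-2H-chromen-6-ol, centres as in 15 | O[C@@]1(C)CC[C@@H]2OC(C)(C)[C@@H](O[Si](C)(C)C(C)(C)C)C[C@@]2(C)[C@@H]1COCc1ccccc1 | intermediate
18 | 5-[(benzyloxy)methyl]-3-[(tert-butyldimethylsilyl)oxy]-2,2,4a,6-tetramethyloctahydro-2H-chromen-6-yl acetate, centres as in 15 | CC(=O)O[C@@]1(C)CC[C@@H]2OC(C)(C)[C@@H](O[Si](C)(C)C(C)(C)C)C[C@@]2(C)[C@@H]1COCc1ccccc1 | intermediate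
19 | 5-[(benzyloxy)methyl]-3-hydroxy-2,2,4a,6-tetramethyloctahydro-2H-chromen-6-yl acetate, centres as in 15 | CC(=O)O[C@@]1(C)CC[C@@H]2OC(C)(C)[C@@H](O)C[C@@]2(C)[C@@H]1COCc1ccccc1 | intermediate
20 | 5-[(benzyloxy)methyl]-2,2,4a,6-tetramethyl-3-oxooctahydro-2H-chromen-6-yl acetate (trans-fused pyranone; C14, C15, C21, C24 arranged as in 42) | CC(=O)O[C@@]1(C)CC[C@@H]2OC(C)(C)C(=O)C[C@@]2(C)[C@@H]1COCc1ccccc1 | intermediate
21 | trimethylsilyldiazomethane | C[Si](C)(C)C=[N+]=[N-] | starting material
22 | 6-[(benzyloxy)methyl]-2,2,5a,7-tetramethyl-3-oxo-4-(trimethylsilyl)decahydro-1-benzoxepin-7-yl acetate (C17 epimers; other centres as in 20) | CC(=O)O[C@@]1(C)CC[C@@H]2OC(C)(C)C(=O)C([Si](C)(C)C)C[C@@]2(C)[C@@H]1COCc1ccccc1 | intermediate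
23 | 6-[(benzyloxy)methyl]-2,2,5a,7-tetramethyl-3-oxodecahydro-1-benzoxepin-7-yl acetate (rings C and D; centres as in 42) | CC(=O)O[C@@]1(C)CC[C@@H]2OC(C)(C)C(=O)CC[C@@]2(C)[C@@H]1COCc1ccccc1 | intermediate
24 | 6-(hydroxymethyl)-2,2,5a,7-tetramethyl-3-oxodecahydro-1-benzoxepin-7-yl acetate, centres as in 42 | CC(=O)O[C@@]1(C)CC[C@@H]2OC(C)(C)C(=O)CC[C@@]2(C)[C@@H]1CO | intermediate
25 | 6-formyl-2,2,5a,7-tetramethyl-3-oxodecahydro-1-benzoxepin-7-yl acetate, centres as in 42 | CC(=O)O[C@@]1(C)CC[C@@H]2OC(C)(C)C(=O)CC[C@@]2(C)[C@@H]1C=O | intermediate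
26 | tert-butyldimethyl[(2,2,4a-trimethyl-5-methylideneoctahydro-2H-chromen-3-yl)oxy]silane, centres as in 10 | C1CC[C@@H]2OC(C)(C)[C@@H](O[Si](C)(C)C(C)(C)C)C[C@@]2(C)C1=C | intermediate
27 | 2,2,4a-trimethyl-5-methylideneoctahydro-2H-chromen-3-ol, centres as in 10 | C1CC[C@@H]2OC(C)(C)[C@@H](O)C[C@@]2(C)C1=C | intermediate
28 | 2,2,4a-trimethyl-5-methylidenehexahydro-2H-chromen-3(4H)-one (trans-fused; C4 and C10 as in 42) | C1CC[C@@H]2OC(C)(C)C(=O)C[C@@]2(C)C1=C | intermediate
29 | 2,2,5a-trimethyl-6-methylidene-4-(trimethylsilyl)octahydro-1-benzoxepin-3(2H)-one (C8 epimers) | C1CC[C@@H]2OC(C)(C)C(=O)C([Si](C)(C)C)C[C@@]2(C)C1=C | intermediate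
30 | 2,2,5a-trimethyl-6-methylideneoctahydro-1-benzoxepin-3(2H)-one (trans-fused; C4 and C10 as in 42) | C1CC[C@@H]2OC(C)(C)C(=O)CC[C@@]2(C)C1=C | intermediate
31 | (3S)-2,2,5a-trimethyl-6-methylidenedecahydro-1-benzoxepin-3-ol (C4, C7, C10 as in 42) | C1CC[C@@H]2OC(C)(C)[C@@H](O)CC[C@@]2(C)C1=C | intermediate
32 | 3-(benzyloxy)-2,2,5a-trimethyl-6-methylidenedecahydro-1-benzoxepine, centres as in 31 | C1CC[C@@H]2OC(C)(C)[C@@H](OCc3ccccc3)CC[C@@]2(C)C1=C | intermediate
33 | 3-(benzyloxy)-2,2,5a-trimethyl-6-methylidenedecahydro-1-benzoxepin-7-ol (both epimers at target C1; other centres as in 31) | OC1CC[C@@H]2OC(C)(C)[C@@H](OCc3ccccc3)CC[C@@]2(C)C1=C | intermediate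
34 | 3-(benzyloxy)-2,2,5a-trimethyl-6-methylideneoctahydro-1-benzoxepin-7(2H)-one, centres as in 31 | O=C1CC[C@@H]2OC(C)(C)[C@@H](OCc3ccccc3)CC[C@@]2(C)C1=C | intermediate
35 | 3-(benzyloxy)-2,2,5a-trimethyl-6-{[(1-phenyl-1H-tetrazol-5-yl)sulfanyl]methyl}octahydro-1-benzoxepin-7(2H)-one (C11–H axial, C12 arm equatorial) | O=C1CC[C@@H]2OC(C)(C)[C@@H](OCc3ccccc3)CC[C@@]2(C)[C@@H]1CSc1nnnn1-c1ccccc1 | intermediate
36 | 3-(benzyloxy)-2,2,5a,7-tetramethyl-6-{[(1-phenyl-1H-tetrazol-5-yl)sulfanyl]methyl}decahydro-1-benzoxepin-7-ol (C1 hydroxyl axial, C1 methyl equatorial; C1, C4, C7, C10, C11 as in 42) | O[C@]1(C)CC[C@@H]2OC(C)(C)[C@@H](OCc3ccccc3)CC[C@@]2(C)[C@@H]1CSc1nnnn1-c1ccccc1 | intermediate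
37 | 3-(benzyloxy)-2,2,5a,7-tetramethyl-6-{[(1-phenyl-1H-tetrazol-5-yl)sulfonyl]methyl}decahydro-1-benzoxepin-7-ol, centres as in 36 | O[C@]1(C)CC[C@@H]2OC(C)(C)[C@@H](OCc3ccccc3)CC[C@@]2(C)[C@@H]1CS(=O)(=O)c1nnnn1-c1ccccc1 | intermediate
38 | C1 trimethylsilyl ether of 37 | C[Si](C)(C)O[C@]1(C)CC[C@@H]2OC(C)(C)[C@@H](OCc3ccccc3)CC[C@@]2(C)[C@@H]1CS(=O)(=O)c1nnnn1-c1ccccc1 | intermediate
39 | 12,13-didehydro derivative of 42 with C1 trimethylsilyl ether, C7 benzyl ether and C1 not acetylated (E/Z mixture, mainly E) | C[Si](C)(C)O[C@]1(C)CC[C@@H]2OC(C)(C)[C@@H](OCc3ccccc3)CC[C@@]2(C)[C@@H]1C=C[C@H]1[C@]2(C)CCC(=O)C(C)(C)O[C@H]2CC[C@]1(C)OC(C)=O | intermediate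
40 | 12,13-didehydro 7-O-benzyl 1-O-deacetyl derivative of 42 (E/Z mixture) | O[C@]1(C)CC[C@@H]2OC(C)(C)[C@@H](OCc3ccccc3)CC[C@@]2(C)[C@@H]1C=C[C@H]1[C@]2(C)CCC(=O)C(C)(C)O[C@H]2CC[C@]1(C)OC(C)=O | intermediate
41 | 12,13-didehydro 7-O-benzyl derivative of 42 (E/Z mixture) | CC(=O)O[C@]1(C)CC[C@@H]2OC(C)(C)[C@@H](OCc3ccccc3)CC[C@@]2(C)[C@@H]1C=C[C@H]1[C@]2(C)CCC(=O)C(C)(C)O[C@H]2CC[C@]1(C)OC(C)=O | intermediate
42 | 6-{2-[7-acetoxy-3-hydroxy-2,2,5a,7-tetramethyldecahydro-1-benzoxepin-6-yl]ethyl}-2,2,5a,7-tetramethyl-3-oxodecahydro-1-benzoxepin-7-yl acetate; in target locants (1R,4S,7S,10S,11S,14S,15S,21S,24S) | CC(=O)O[C@]1(C)CC[C@@H]2OC(C)(C)[C@@H](O)CC[C@@]2(C)[C@@H]1CC[C@H]1[C@]2(C)CCC(=O)C(C)(C)O[C@H]2CC[C@]1(C)OC(C)=O | target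

## Step count and least certain steps

Total: 35 steps (1–7 shared, 8–20 keto half, 21–32 hydroxy half, 33–35 after the union). Longest linear sequence: 23 steps (1–20, then 33–35).

**Step 18 (key step).** What may go wrong: migration of C19 in competition with C16, a second homologation, or Lewis acid-induced ionisation of the tertiary acetate, since BF3 is used in stoichiometric amount. The fallback sets out from 20 and returns at 24; it inserts the carbon by cyclopropanation and oxidative ring opening instead of by a diazo compound. Soft enolisation of 20 (TMSOTf, Et3N), possible only towards C16, gives the silyl enol ether F1, and Et2Zn/CH2I2 gives the siloxycyclopropane F2. FeCl3 in DMF cleaves the internal cyclopropane bond to the β-chloro oxepanone F3, and NaOAc in methanol eliminates HCl to the oxepenone F4. Hydrogenation over Pd/C saturates C16=C17 and removes the benzyl group, giving 24.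

**Step 3.** What may go wrong: slow hydride transfer through the bridged transition state, or retro-aldol opening of the samarium aldolate of this α-quaternary ketol. The fallback sets out from 4 and returns at 9. Benzyl trichloroacetimidate with catalytic TfOH gives the benzyl ether F5. SmI2 in THF/MeOH, which reduces β-alkoxy ketones to 1,3-anti alcohols through a chelated ketyl, gives the anti alcohol F6. The conditions of steps 4 and 5 give the pyranol benzyl ether F7 and its silyl ether F8, and hydrogenolysis (H2, Pd/C) gives 9.

**Step 4.** What may go wrong: 5-exo opening at C18 competing with the 6-endo mode. The fallback sets out from 6 and returns at 7. The 5-exo product, the tetrahydrofuranyl carbinol F9, is not a dead end: in aqueous HClO4/THF the tertiary hydroxyl ionises with participation of the ring oxygen, and water opens the bridged oxonium ion at C18. This furanoid-to-pyranoid isomerisation involves two inversions at C18 and so gives 7 with the same C18 configuration.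

**Step 11.** What may go wrong: sluggish epoxidation of the hindered, electron-poor tetrasubstituted alkene, and erosion of the C14 configuration in the following SmI2 step. The fallback sets out from 13 and returns at 16. i-Bu2AlH reduces 13 to the allylic alcohol F10; hydroboration with BH3·THF (boron to the less hindered C24, from the face anti to the C15 methyl) and oxidation with H2O2/NaOH place C14–H and C24–OH cis on that face and give diol 16.

**Step 33.** What may go wrong: enolisation of the β-acetoxy aldehyde with loss of acetate, or acetyl transfer from O24 to the intermediate C13 alkoxide before the Smiles rearrangement. The fallback sets out from 34 and returns at 40; it uses a Wittig reaction, whose oxaphosphetane offers no free alkoxide. MeMgBr/CeCl3 adds to 34 to give the tertiary allylic alcohol F11. Hydroboration–oxidation (9-borabicyclo[3.3.1]nonane, then H2O2/NaOH), from the face anti to the axial C10 methyl and C1 hydroxyl, gives diol F12. I2/PPh3/imidazole gives the iodide F13, and PPh3 at 90 °C gives the phosphonium iodide F14. Its oxido ylide (2 equiv NaN(SiMe3)2) reacts with 25 to give 40.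

## Further compounds

F1 | step 18 | trimethylsilyl enol ether of 20 (C16=C18) | CC(=O)O[C@@]1(C)CC[C@@H]2OC(C)(C)C(O[Si](C)(C)C)=C[C@@]2(C)[C@@H]1COCc1ccccc1
F2 | step 18 | siloxycyclopropane from F1 (three-membered ring C16–C17–C18) | CC(=O)O[C@@]1(C)CC[C@@H]2OC(C)(C)C3(O[Si](C)(C)C)CC3[C@@]2(C)[C@@H]1COCc1ccccc1
F3 | step 18 | C16-chloro analogue of 23 (β-chloro oxepanone) | CC(=O)O[C@@]1(C)CC[C@@H]2OC(C)(C)C(=O)CC(Cl)[C@@]2(C)[C@@H]1COCc1ccccc1
F4 | step 18 | 16,17-didehydro analogue of 23 (oxepenone) | CC(=O)O[C@@]1(C)CC[C@@H]2OC(C)(C)C(=O)C=C[C@@]2(C)[C@@H]1COCc1ccccc1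
F5 | step 3 | benzyl ether of 4 | O=C1CCC[C@H](OCc2ccccc2)[C@]1(C)CC=C(C)C
F6 | step 3 | anti alcohol: 3-(benzyloxy)-2-methyl-2-(3-methylbut-2-en-1-yl)cyclohexan-1-ol, hydroxyl trans to prenyl and to the benzyloxy group | O[C@H]1CCC[C@H](OCc2ccccc2)[C@]1(C)CC=C(C)C
F7 | step 3 | 5-O-benzyl analogue of 7 (free C18 hydroxyl) | C1CC[C@@H]2OC(C)(C)[C@@H](O)C[C@@]2(C)[C@H]1OCc1ccccc1
F8 | step 3 | 5-O-benzyl analogue of 8 | C1CC[C@@H]2OC(C)(C)[C@@H](O[Si](C)(C)C(C)(C)C)C[C@@]2(C)[C@H]1OCc1ccccc1
F9 | step 4 | trans-fused 2-(2-hydroxypropan-2-yl)-3a-methyloctahydro-1-benzofuran-4-yl acetate (5-exo product) | C1CC[C@@H]2O[C@@H](C(C)(C)O)C[C@@]2(C)[C@H]1OC(C)=O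
F10 | step 11 | allylic alcohol from 13: {3-[(tert-butyldimethylsilyl)oxy]-2,2,4a,6-tetramethyl-3,4,4a,7,8,8a-hexahydro-2H-chromen-5-yl}methanol | CC=1CC[C@@H]2OC(C)(C)[C@@H](O[Si](C)(C)C(C)(C)C)C[C@@]2(C)C=1CO
F11 | step 33 | 3-(benzyloxy)-2,2,5a,7-tetramethyl-6-methylidenedecahydro-1-benzoxepin-7-ol (C1 hydroxyl axial) | O[C@]1(C)CC[C@@H]2OC(C)(C)[C@@H](OCc3ccccc3)CC[C@@]2(C)C1=C
F12 | step 33 | 3-(benzyloxy)-6-(hydroxymethyl)-2,2,5a,7-tetramethyldecahydro-1-benzoxepin-7-ol | O[C@]1(C)CC[C@@H]2OC(C)(C)[C@@H](OCc3ccccc3)CC[C@@]2(C)[C@@H]1CO
F13 | step 33 | 3-(benzyloxy)-6-(iodomethyl)-2,2,5a,7-tetramethyldecahydro-1-benzoxepin-7-ol | O[C@]1(C)CC[C@@H]2OC(C)(C)[C@@H](OCc3ccccc3)CC[C@@]2(C)[C@@H]1CI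
F14 | step 33 | {[3-(benzyloxy)-7-hydroxy-2,2,5a,7-tetramethyldecahydro-1-benzoxepin-6-yl]methyl}triphenylphosphonium iodide | O[C@]1(C)CC[C@@H]2OC(C)(C)[C@@H](OCc3ccccc3)CC[C@@]2(C)[C@@H]1C[P+](c1ccccc1)(c1ccccc1)c1ccccc1.[I-]
A1 | alternative 1 | (S)-4-[(tert-butyldimethylsilyl)oxy]-3-methylcyclohex-2-en-1-one | O=C1CC[C@H](O[Si](C)(C)C(C)(C)C)C(C)=C1
A2 | alternative 1 | ring B ketone: 4-[(tert-butyldimethylsilyl)oxy]-2-(hydroxymethyl)-3-methyl-3-(4-methylpent-3-en-1-yl)cyclohexan-1-one (silyloxy group trans to the C9 chain) | O=C1CC[C@H](O[Si](C)(C)C(C)(C)C)[C@@](C)(CCC=C(C)C)[C@@H]1CO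
A3 | alternative 2 | straight (2+2) photoadduct holding ring B (C1 ethylene ketal, C11 benzyloxymethyl) and the C4–C8 cyclobutane bond | CC1(C)O[C@@]23CCC4(OCCO4)[C@@H](COCc4ccccc4)[C@]2(C)C[C@H]3C1=O
A4 | alternative 3 | 6-[(benzyloxy)methyl]-2,2,5a-trimethyl-7-methylidenedecahydro-1-benzoxepin-3-ol (rings A and B, free C7 carbinol) | C=C1CC[C@@H]2OC(C)(C)[C@@H](O)CC[C@@]2(C)[C@@H]1COCc1ccccc1
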